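**Retrosynthetic overview**

1. Numbering (terpenoid): ring A = C1–C5 and C10 (C1=C10; C4 bears Me C18 and CO2Me C19); ring B = C5–C10 (C8 bears Me C17; C9 bears Me C20 and the side chain C11–C16).
2. Ring B is closed last, through C6–C7, by a reductive decarboxylative 6-endo radical cyclisation: a C6 radical, released from a C5–CH2–CO2H arm (carboxyl = traceless activating group), adds to the isopropenyl group C7=C8(C17) on C9, and the same step sets C8.
3. Enabling feature: the 1,1-disubstituted C7=C8 alkene stands on quaternary C9, which the sp2 carbon C10 of ring A holds 1,3 to the C5–C6 arm, so attack at C7 closes ring B and leaves a tertiary C8 radical.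
4. The C5–C6 arm, C5 and the C1=C10 alkene come from an Ireland–Claisen rearrangement (C1–O to C5–C6) on ring A, which is formed first by an enantioselective Michael/aldol annulation (sets C4) followed by CBS reduction.
5. Quaternary C9 comes from a copper-catalysed enantioselective SN2' alkenylation of an allylic phosphate made from hexa-1,5-diyne; order of ring formation: ring A, then ring B.

Key step: step 14

Remark: hexa-1,5-diyne and methyl 2-methyl-3-oxopropanoate are taken as purchasable, and in steps 4, 9 and 10 the catalyst antipode to be used is the one expected to give the configuration drawn (the mirror-image catalysts are equally accessible).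

**Route**

Step 1
Reactants: 1 hexa-1,5-diyne
Product: 3 (2E,6E)-3,6-dimethylocta-2,6-diene-1,8-diol, via bis-alkenylalane 2 (not isolated)
Conditions: Me3Al (5 equiv), Cp2ZrCl2 (0.4 equiv), CH2Cl2, 0 °C to rt; then (CH2O)n, THF, 0 °C to rt; aq. NH4Cl
Reagents that add atoms: trimethylaluminium C[Al](C)C; formaldehyde (from paraformaldehyde) C=O
Why: Negishi zirconium-catalysed carboalumination adds methyl and aluminium syn across each terminal alkyne with aluminium on the terminal carbon, and hydroxymethylation of the two alkenyl–aluminium bonds with retention should give the E,E-diol.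

Step 2
Reactants: 3 (2E,6E)-3,6-dimethylocta-2,6-diene-1,8-diol
Product: 4 (2E,6E)-8-{[tert-butyl(dimethyl)silyl]oxy}-3,6-dimethylocta-2,6-dien-1-ol
Conditions: NaH (1.0 equiv), THF, 0 °C; TBSCl (1.0 equiv), rt
Reagents that add atoms: tert-butyldimethylsilyl chloride CC(C)(C)[Si](C)(C)Cl
Why: Silyl ether formation on the monosodium alkoxide of a symmetric diol is a standard mono-protection, and the two ends are equivalent so no regiochemical question arises.

Step 3
Reactants: 4 mono-silyl ether
Product: 5 (2E,6E)-8-{[tert-butyl(dimethyl)silyl]oxy}-3,6-dimethylocta-2,6-dien-1-yl diethyl phosphate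
Conditions: ClP(O)(OEt)2 (1.2 equiv), Et3N, DMAP (cat.), CH2Cl2, 0 °C
Reagents that add atoms: diethyl chlorophosphate CCOP(=O)(Cl)OCC
Why: O-Phosphorylation of the primary allylic alcohol installs the leaving group for allylic substitution without touching the alkene geometry.

Step 4
Reactants: 5 allylic phosphate
Product: 6 tert-butyl{[(2E,6R)-6-ethenyl-3,6,7-trimethylocta-2,7-dien-1-yl]oxy}dimethylsilane
Conditions: prop-1-en-2-yl(diisobutyl)aluminium (1.5 equiv), CuCl2·2H2O (2 mol %), chiral sulfonate-bearing imidazolinium salt (N-heterocyclic carbene precursor, 2.5 mol %), THF, −30 °C; aq. work-up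
Reagents that add atoms: prop-1-en-2-yl(diisobutyl)aluminium CC(=C)[Al](CC(C)C)CC(C)C
Why: Copper-catalysed enantioselective allylic substitution (SN2') passes the alkenyl group from aluminium via copper to the γ-carbon of the E-trisubstituted allylic phosphate, the chiral carbene ligand selecting the alkene face, so the all-carbon quaternary centre (future C9) should form with R configuration, while the allylic silyl ether at the far end is no leaving group.

Step 5
Reactants: 6 triene silyl ether
Product: 8 (3R)-3-[(3E)-5-{[tert-butyl(dimethyl)silyl]oxy}-3-methylpent-3-en-1-yl]-3,4-dimethylpent-4-en-1-ol, via catechol boronate 7 (not isolated)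
Conditions: catecholborane (1.3 equiv), RhCl(PPh3)3 (2 mol %), THF, 0 °C to rt; then NaOH, H2O2, 0 °C
Reagents that add atoms: hydrogen peroxide OO
Why: Rhodium-catalysed hydroboration is anti-Markovnikov and selects the monosubstituted vinyl group over the 1,1-disubstituted and trisubstituted alkenes, and oxidation of the C–B bond with retention gives the primary alcohol.

Step 6
Reactants: 8 primary alcohol
Product: 9 (3R)-3-[(3E)-5-{[tert-butyl(dimethyl)silyl]oxy}-3-methylpent-3-en-1-yl]-3,4-dimethylpent-4-enal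
Conditions: Dess–Martin periodinane (1.2 equiv), pyridine, CH2Cl2, 0 °C to rt
Reagents that add atoms: none
Why: Dess–Martin oxidation converts the primary alcohol into the aldehyde under conditions that leave the silyl ether and the three alkenes untouched.

Step 7
Reactants: 9 aldehyde
Product: 10 (5R)-5-[(3E)-5-{[tert-butyl(dimethyl)silyl]oxy}-3-methylpent-3-en-1-yl]-5,6-dimethylhepta-1,6-dien-3-ol (both C3 epimers)
Conditions: CH2=CHMgBr (1.2 equiv), THF, −78 °C; then H2O
Reagents that add atoms: vinylmagnesium bromide C=C[Mg]Br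
Why: Grignard 1,2-addition to the aldehyde gives the secondary allylic alcohol as a mixture at the carbinol carbon, which does not matter because this centre is oxidised in the next step.

Step 8
Reactants: 10 allylic alcohol
Product: 11 (5R)-5-[(3E)-5-{[tert-butyl(dimethyl)silyl]oxy}-3-methylpent-3-en-1-yl]-5,6-dimethylhepta-1,6-dien-3-one
Conditions: Dess–Martin periodinane (1.2 equiv), pyridine, CH2Cl2, 0 °C
Reagents that add atoms: none
Why: Dess–Martin oxidation of the allylic alcohol gives the vinyl ketone, which is used at once because it polymerises on storage.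

Step 9
Reactants: 11 vinyl ketone; 12 methyl 2-methyl-3-oxopropanoate
Product: 14 methyl (1S)-3-[(3S,6E)-8-{[tert-butyl(dimethyl)silyl]oxy}-2,3,6-trimethylocta-1,6-dien-3-yl]-1-methyl-4-oxocyclohex-2-ene-1-carboxylate, via Michael adduct 13 (not isolated)
Conditions: 12 (1.5 equiv), quinidine-derived bifunctional squaramide (10 mol %), toluene, −20 °C; then pyrrolidine (0.3 equiv), AcOH (0.3 equiv), 40 °C
Reagents that add atoms: none
Why: Organocatalytic enantioselective Michael addition of the formyl ester to the vinyl ketone sets the quaternary centre (future C4) as S under catalyst control, and the following amine-mediated intramolecular aldol condensation (Robinson annulation) can only join the ketone α-carbon next to the quaternary centre (C10) to the non-enolisable aldehyde (C5), which closes ring A as the 2-substituted cyclohexenone.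

Step 10
Reactants: 14 enone
Product: 15 methyl (1S,4R)-3-[(3S,6E)-8-{[tert-butyl(dimethyl)silyl]oxy}-2,3,6-trimethylocta-1,6-dien-3-yl]-4-hydroxy-1-methylcyclohex-2-ene-1-carboxylate
Conditions: (S)-2-methyl-CBS-oxazaborolidine (0.2 equiv), catecholborane (1.5 equiv), toluene, −78 °C; aq. work-up
Reagents that add atoms: none
Why: Corey–Bakshi–Shibata reduction delivers hydride to one face of the enone carbonyl under catalyst control, the substituted alkene carbon acting as the large group, so the carbinol centre (C1) should form as R with the hydroxyl on the ring face that the C5–C6 bond has to take later.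

Step 11
Reactants: 15 allylic alcohol
Product: 16 methyl (1S,4R)-4-(acetyloxy)-3-[(3S,6E)-8-{[tert-butyl(dimethyl)silyl]oxy}-2,3,6-trimethylocta-1,6-dien-3-yl]-1-methylcyclohex-2-ene-1-carboxylate
Conditions: Ac2O, pyridine, DMAP (cat.), CH2Cl2, rt
Reagents that add atoms: acetic anhydride CC(=O)OC(C)=O
Why: DMAP-catalysed acetylation of the secondary allylic alcohol proceeds with retention at C1.

Step 12
Reactants: 16 allylic acetate
Product: 19 [(1R,6S)-2-[(3S,6E)-8-{[tert-butyl(dimethyl)silyl]oxy}-2,3,6-trimethylocta-1,6-dien-3-yl]-6-(methoxycarbonyl)-6-methylcyclohex-2-en-1-yl]acetic acid, via silyl ketene acetal 17 (not isolated), via trimethylsilyl ester 18 (not isolated)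
Conditions: LiN(i-Pr)2 (1.3 equiv), THF, −78 °C; TMSCl, Et3N, −78 °C to rt, then 60 °C; aq. citric acid
Reagents that add atoms: none
Why: Ireland–Claisen rearrangement of the silyl ketene acetal runs suprafacially through a boat-like [3,3] transition state on the oxygen-bearing ring face, which transfers the C1–O configuration to C5 (R), forms the C5–C6 bond and moves the alkene to C1=C10; the ring ester has no α-hydrogen and is not enolised.

Step 13
Reactants: 19 carboxylic acid
Product: 20 1,3-dioxo-1,3-dihydro-2H-isoindol-2-yl [(1R,6S)-2-[(3S,6E)-8-{[tert-butyl(dimethyl)silyl]oxy}-2,3,6-trimethylocta-1,6-dien-3-yl]-6-(methoxycarbonyl)-6-methylcyclohex-2-en-1-yl]acetate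
Conditions: N-hydroxyphthalimide (1.1 equiv), N,N'-diisopropylcarbodiimide (1.1 equiv), DMAP (cat.), CH2Cl2, rt
Reagents that add atoms: N-hydroxyphthalimide O=C1c2ccccc2C(=O)N1O
Why: Carbodiimide (Steglich-type) esterification turns the acid into the redox-active N-acyloxyphthalimide without touching any stereocentre.

Step 14
Reactants: 20 N-acyloxyphthalimide
Product: 21 methyl (1S,5S,6R,8aR)-5-[(3E)-5-{[tert-butyl(dimethyl)silyl]oxy}-3-methylpent-3-en-1-yl]-1,5,6-trimethyl-1,2,3,5,6,7,8,8a-octahydronaphthalene-1-carboxylate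
Conditions: Ru(bpy)3(PF6)2 (2 mol %), Hantzsch ester (diethyl 2,6-dimethyl-1,4-dihydropyridine-3,5-dicarboxylate, 1.5 equiv), degassed CH2Cl2 (0.01 M), blue LEDs, rt
Reagents that add atoms: none
Why: The photoexcited ruthenium complex is reduced by the Hantzsch ester, and the resulting monovalent ruthenium transfers an electron to the N-acyloxyphthalimide, which loses phthalimide anion and CO2 to give the primary C6 radical; this adds to the CH2 terminus (C7) of the isopropenyl group, and the tertiary C8 radical is then reduced by hydrogen-atom transfer from the Hantzsch ester. The closest known reaction type is the reductive decarboxylative radical cyclisation of redox-active esters, combined with the 6-endo closure that is usual for hex-5-enyl radicals carrying a substituent on the internal alkene carbon. Ring B closes 6-endo-trig, because the 5-exo mode would need attack on the fully substituted C8 next to quaternary C9 whereas C7 is open and attack there gives a tertiary radical, and because sp2 C10 with the geminal substituents on C9 holds the C5–C6 arm and the alkene close together. The one new stereocentre, C8, should be set by substrate control: in the chair-like ring B (C5–H and the C20 methyl axial on one face) the hydrogen donor approaches C8 from the opposite face, so C17 becomes equatorial and cis to C20 (R at C8). The step needs cyclisation to outrun reduction of the C6 radical and 3-exo attack on C1=C10, which high dilution, the slow hydrogen donor and the unhindered 1,1-disubstituted acceptor should secure; the trisubstituted alkenes, the silyl ether and the ester are inert to these mild reductive conditions.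

Step 15
Reactants: 21 bicyclic silyl ether
Product: 22 methyl (1S,5S,6R,8aR)-5-[(3E)-5-hydroxy-3-methylpent-3-en-1-yl]-1,5,6-trimethyl-1,2,3,5,6,7,8,8a-octahydronaphthalene-1-carboxylate
Conditions: TBAF (1.2 equiv), THF, 0 °C to rt
Reagents that add atoms: none
Why: Fluoride-mediated desilylation frees the primary allylic alcohol, the hindered methyl ester and the alkenes being inert.

Step 16
Reactants: 22 allylic alcohol
Product: 23 methyl (1S,5S,6R,8aR)-1,5,6-trimethyl-5-[(3E)-3-methyl-5-(propanoyloxy)pent-3-en-1-yl]-1,2,3,5,6,7,8,8a-octahydronaphthalene-1-carboxylate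
Conditions: (EtCO)2O (1.5 equiv), Et3N, DMAP (cat.), CH2Cl2, 0 °C to rt
Reagents that add atoms: propanoic anhydride CCC(=O)OC(=O)CC
Why: DMAP-catalysed acylation of the primary allylic alcohol gives the propanoate and completes the target without affecting any stereocentre.

**Compound list**

1 | hexa-1,5-diyne | C#CCCC#C | starting material
2 | [(1E,5E)-2,5-dimethylhexa-1,5-diene-1,6-diyl]bis(dimethylalumane) | C[Al](C)/C=C(\C)CC/C(C)=C/[Al](C)C | intermediate
3 | (2E,6E)-3,6-dimethylocta-2,6-diene-1,8-diol | OC/C=C(\C)CC/C(C)=C/CO | intermediate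
4 | (2E,6E)-8-{[tert-butyl(dimethyl)silyl]oxy}-3,6-dimethylocta-2,6-dien-1-ol | CC(C)(C)[Si](C)(C)OC/C=C(\C)CC/C(C)=C/CO | intermediate
5 | (2E,6E)-8-{[tert-butyl(dimethyl)silyl]oxy}-3,6-dimethylocta-2,6-dien-1-yl diethyl phosphate | CC(C)(C)[Si](C)(C)OC/C=C(\C)CC/C(C)=C/COP(=O)(OCC)OCC | intermediate
6 | tert-butyl{[(2E,6R)-6-ethenyl-3,6,7-trimethylocta-2,7-dien-1-yl]oxy}dimethylsilane | CC(C)(C)[Si](C)(C)OC/C=C(\C)CC[C@](C(C)=C)(C)C=C | intermediate
7 | 2-[(3S)-3-[(3E)-5-{[tert-butyl(dimethyl)silyl]oxy}-3-methylpent-3-en-1-yl]-3,4-dimethylpent-4-en-1-yl]-1,3,2-benzodioxaborole | CC(C)(C)[Si](C)(C)OC/C=C(\C)CC[C@](C(C)=C)(C)CCB1Oc2ccccc2O1 | intermediate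
8 | (3R)-3-[(3E)-5-{[tert-butyl(dimethyl)silyl]oxy}-3-methylpent-3-en-1-yl]-3,4-dimethylpent-4-en-1-ol | CC(C)(C)[Si](C)(C)OC/C=C(\C)CC[C@](C(C)=C)(C)CCO | intermediate
9 | (3R)-3-[(3E)-5-{[tert-butyl(dimethyl)silyl]oxy}-3-methylpent-3-en-1-yl]-3,4-dimethylpent-4-enal | CC(C)(C)[Si](C)(C)OC/C=C(\C)CC[C@](C(C)=C)(C)CC=O | intermediate
10 | (5R)-5-[(3E)-5-{[tert-butyl(dimethyl)silyl]oxy}-3-methylpent-3-en-1-yl]-5,6-dimethylhepta-1,6-dien-3-ol (both C3 epimers) | CC(C)(C)[Si](C)(C)OC/C=C(\C)CC[C@](C(C)=C)(C)CC(O)C=C | intermediate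
11 | (5R)-5-[(3E)-5-{[tert-butyl(dimethyl)silyl]oxy}-3-methylpent-3-en-1-yl]-5,6-dimethylhepta-1,6-dien-3-one | CC(C)(C)[Si](C)(C)OC/C=C(\C)CC[C@](C(C)=C)(C)CC(=O)C=C | intermediate
12 | methyl 2-methyl-3-oxopropanoate (methyl 2-formylpropanoate) | CC(C=O)C(=O)OC | starting material
13 | methyl (2S,7R)-7-[(3E)-5-{[tert-butyl(dimethyl)silyl]oxy}-3-methylpent-3-en-1-yl]-2-formyl-2,7,8-trimethyl-5-oxonon-8-enoate | CC(C)(C)[Si](C)(C)OC/C=C(\C)CC[C@](C(C)=C)(C)CC(=O)CC[C@](C)(C(=O)OC)C=O | intermediate
14 | methyl (1S)-3-[(3S,6E)-8-{[tert-butyl(dimethyl)silyl]oxy}-2,3,6-trimethylocta-1,6-dien-3-yl]-1-methyl-4-oxocyclohex-2-ene-1-carboxylate | CC(C)(C)[Si](C)(C)OC/C=C(\C)CC[C@](C(C)=C)(C)C1=C[C@@](C)(C(=O)OC)CCC1=O | intermediate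
15 | methyl (1S,4R)-3-[(3S,6E)-8-{[tert-butyl(dimethyl)silyl]oxy}-2,3,6-trimethylocta-1,6-dien-3-yl]-4-hydroxy-1-methylcyclohex-2-ene-1-carboxylate | CC(C)(C)[Si](C)(C)OC/C=C(\C)CC[C@](C(C)=C)(C)C1=C[C@@](C)(C(=O)OC)CC[C@H]1O | intermediate
16 | methyl (1S,4R)-4-(acetyloxy)-3-[(3S,6E)-8-{[tert-butyl(dimethyl)silyl]oxy}-2,3,6-trimethylocta-1,6-dien-3-yl]-1-methylcyclohex-2-ene-1-carboxylate | CC(C)(C)[Si](C)(C)OC/C=C(\C)CC[C@](C(C)=C)(C)C1=C[C@@](C)(C(=O)OC)CC[C@H]1OC(C)=O | intermediate
17 | methyl (1S,4R)-3-[(3S,6E)-8-{[tert-butyl(dimethyl)silyl]oxy}-2,3,6-trimethylocta-1,6-dien-3-yl]-1-methyl-4-({1-[(trimethylsilyl)oxy]ethenyl}oxy)cyclohex-2-ene-1-carboxylate | CC(C)(C)[Si](C)(C)OC/C=C(\C)CC[C@](C(C)=C)(C)C1=C[C@@](C)(C(=O)OC)CC[C@H]1OC(=C)O[Si](C)(C)C | intermediate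
18 | trimethylsilyl [(1R,6S)-2-[(3S,6E)-8-{[tert-butyl(dimethyl)silyl]oxy}-2,3,6-trimethylocta-1,6-dien-3-yl]-6-(methoxycarbonyl)-6-methylcyclohex-2-en-1-yl]acetate | CC(C)(C)[Si](C)(C)OC/C=C(\C)CC[C@](C(C)=C)(C)C1=CCC[C@](C)(C(=O)OC)[C@@H]1CC(=O)O[Si](C)(C)C | intermediate
19 | [(1R,6S)-2-[(3S,6E)-8-{[tert-butyl(dimethyl)silyl]oxy}-2,3,6-trimethylocta-1,6-dien-3-yl]-6-(methoxycarbonyl)-6-methylcyclohex-2-en-1-yl]acetic acid | CC(C)(C)[Si](C)(C)OC/C=C(\C)CC[C@](C(C)=C)(C)C1=CCC[C@](C)(C(=O)OC)[C@@H]1CC(=O)O | intermediate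
20 | 1,3-dioxo-1,3-dihydro-2H-isoindol-2-yl [(1R,6S)-2-[(3S,6E)-8-{[tert-butyl(dimethyl)silyl]oxy}-2,3,6-trimethylocta-1,6-dien-3-yl]-6-(methoxycarbonyl)-6-methylcyclohex-2-en-1-yl]acetate | CC(C)(C)[Si](C)(C)OC/C=C(\C)CC[C@](C(C)=C)(C)C1=CCC[C@](C)(C(=O)OC)[C@@H]1CC(=O)ON2C(=O)c3ccccc3C2=O | intermediate
21 | methyl (1S,5S,6R,8aR)-5-[(3E)-5-{[tert-butyl(dimethyl)silyl]oxy}-3-methylpent-3-en-1-yl]-1,5,6-trimethyl-1,2,3,5,6,7,8,8a-octahydronaphthalene-1-carboxylate | CC(C)(C)[Si](C)(C)OC/C=C(\C)CC[C@]1(C)C2=CCC[C@](C)(C(=O)OC)[C@@H]2CC[C@H]1C | intermediate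
22 | methyl (1S,5S,6R,8aR)-5-[(3E)-5-hydroxy-3-methylpent-3-en-1-yl]-1,5,6-trimethyl-1,2,3,5,6,7,8,8a-octahydronaphthalene-1-carboxylate | OC/C=C(\C)CC[C@]1(C)C2=CCC[C@](C)(C(=O)OC)[C@@H]2CC[C@H]1C | intermediate
23 | methyl (1S,5S,6R,8aR)-1,5,6-trimethyl-5-[(3E)-3-methyl-5-(propanoyloxy)pent-3-en-1-yl]-1,2,3,5,6,7,8,8a-octahydronaphthalene-1-carboxylate | CCC(=O)OC/C=C(\C)CC[C@]1(C)C2=CCC[C@](C)(C(=O)OC)[C@@H]2CC[C@H]1C | target

Total step count: 16. Longest linear sequence: 16 steps (1 to 23).

**Steps most likely to fail, with fallbacks**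

Step 14 (key step). The primary C6 radical may take a hydrogen atom before it cyclises, it may attack the C1=C10 bond in a 3-exo mode (homoallyl to cyclopropylcarbinyl rearrangement), or the final hydrogen transfer at C8 may show poor facial selectivity. The fallback closes the same bond by two-electron chemistry and sets out from 15. KH and Bu3SnCH2I give the stannylmethyl ether F1. Tin–lithium exchange (n-BuLi, THF, −78 °C, tolerated by the hindered ester) triggers a Still–Wittig [2,3] rearrangement to the primary alcohol F2, with the same suprafacial transfer of chirality to C5 and the same shift of the alkene to C1=C10. Dess–Martin oxidation gives the aldehyde F3. Me2AlCl (CH2Cl2, −78 °C) promotes an intramolecular carbonyl-ene reaction in which C7 of the isopropenyl group attacks the aldehyde carbon C6 and a C17 hydrogen is transferred, closing ring B as the homoallylic alcohol F4 with an exocyclic C8=C17 bond. NaH, CS2 and MeI give the xanthate F5, and Barton–McCombie deoxygenation (Bu3SnH, AIBN, toluene, 80 °C) gives the exocyclic alkene F6. Hydrogenation of the 1,1-disubstituted alkene (H2, RhCl(PPh3)3, benzene) from the face opposite the axial C20 methyl should set C8 and bring the route back at 21.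

Step 4. The alkenyl group may be delivered at the α-carbon (SN2 instead of SN2'), or the 1,1-disubstituted alkenyl nucleophile may give low facial selectivity at the new quaternary centre. The fallback sets out from 4. ClCO2Me and pyridine give the allylic carbonate F7. Copper-catalysed enantioselective allylic boration (B2pin2, CuCl, chiral imidazolinium salt, NaOMe, THF) places boron on the γ-carbon and gives the tertiary allylboronate F8. Zweifel olefination (prop-1-en-2-yllithium, THF, −78 °C; then I2 and NaOMe) replaces boron by the isopropenyl group with retention at the migrating carbon and comes back to the route at 6.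

Step 9. The Michael addition may proceed with low enantioselectivity because the acyclic formyl-ester enol has no fixed geometry, and retro-Michael cleavage or loss of the formyl group may compete during the aldol stage. The fallback uses auxiliary control and sets out from 12 and 11. Condensation of 12 with (S)-1-phenylethylamine gives the enamino ester F9. Its aza-ene-type Michael addition to 11 (THF, rt) should form the quaternary centre under control of the auxiliary and gives the imine F10. Hydrolysis with aqueous AcOH gives 13, and a separate cyclodehydration (piperidinium acetate, toluene, 60 °C) comes back to the route at 14.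

Further compounds
F1 | step 14 | methyl (1S,4R)-3-[(3S,6E)-8-{[tert-butyl(dimethyl)silyl]oxy}-2,3,6-trimethylocta-1,6-dien-3-yl]-1-methyl-4-[(tributylstannyl)methoxy]cyclohex-2-ene-1-carboxylate | CC(C)(C)[Si](C)(C)OC/C=C(\C)CC[C@](C(C)=C)(C)C1=C[C@@](C)(C(=O)OC)CC[C@H]1OC[Sn](CCCC)(CCCC)CCCC
F2 | step 14 | methyl (1S,2R)-3-[(3S,6E)-8-{[tert-butyl(dimethyl)silyl]oxy}-2,3,6-trimethylocta-1,6-dien-3-yl]-2-(hydroxymethyl)-1-methylcyclohex-3-ene-1-carboxylate | CC(C)(C)[Si](C)(C)OC/C=C(\C)CC[C@](C(C)=C)(C)C1=CCC[C@](C)(C(=O)OC)[C@@H]1CO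
F3 | step 14 | methyl (1S,2R)-3-[(3S,6E)-8-{[tert-butyl(dimethyl)silyl]oxy}-2,3,6-trimethylocta-1,6-dien-3-yl]-2-formyl-1-methylcyclohex-3-ene-1-carboxylate | CC(C)(C)[Si](C)(C)OC/C=C(\C)CC[C@](C(C)=C)(C)C1=CCC[C@](C)(C(=O)OC)[C@@H]1C=O
F4 | step 14 | methyl (1S,5S,8aR)-5-[(3E)-5-{[tert-butyl(dimethyl)silyl]oxy}-3-methylpent-3-en-1-yl]-8-hydroxy-1,5-dimethyl-6-methylidene-1,2,3,5,6,7,8,8a-octahydronaphthalene-1-carboxylate (both C8 epimers) | CC(C)(C)[Si](C)(C)OC/C=C(\C)CC[C@]1(C)C2=CCC[C@](C)(C(=O)OC)[C@@H]2C(O)CC1=C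
F5 | step 14 | methyl (1S,5S,8aR)-5-[(3E)-5-{[tert-butyl(dimethyl)silyl]oxy}-3-methylpent-3-en-1-yl]-1,5-dimethyl-6-methylidene-8-{[(methylsulfanyl)carbonothioyl]oxy}-1,2,3,5,6,7,8,8a-octahydronaphthalene-1-carboxylate (both C8 epimers) | CC(C)(C)[Si](C)(C)OC/C=C(\C)CC[C@]1(C)C2=CCC[C@](C)(C(=O)OC)[C@@H]2C(OC(=S)SC)CC1=C
F6 | step 14 | methyl (1S,5S,8aR)-5-[(3E)-5-{[tert-butyl(dimethyl)silyl]oxy}-3-methylpent-3-en-1-yl]-1,5-dimethyl-6-methylidene-1,2,3,5,6,7,8,8a-octahydronaphthalene-1-carboxylate | CC(C)(C)[Si](C)(C)OC/C=C(\C)CC[C@]1(C)C2=CCC[C@](C)(C(=O)OC)[C@@H]2CCC1=C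
F7 | step 4 | (2E,6E)-8-{[tert-butyl(dimethyl)silyl]oxy}-3,6-dimethylocta-2,6-dien-1-yl methyl carbonate | CC(C)(C)[Si](C)(C)OC/C=C(\C)CC/C(C)=C/COC(=O)OC
F8 | step 4 | tert-butyl{[(2E,6S)-3,6-dimethyl-6-(4,4,5,5-tetramethyl-1,3,2-dioxaborolan-2-yl)octa-2,7-dien-1-yl]oxy}dimethylsilane | CC(C)(C)[Si](C)(C)OC/C=C(\C)CC[C@](B1OC(C)(C)C(C)(C)O1)(C)C=C
F9 | step 9 | methyl (2Z)-2-methyl-3-{[(1S)-1-phenylethyl]amino}prop-2-enoate | COC(=O)/C(C)=C\N[C@@H](C)c1ccccc1
F10 | step 9 | methyl (2S,7R)-7-[(3E)-5-{[tert-butyl(dimethyl)silyl]oxy}-3-methylpent-3-en-1-yl]-2,7,8-trimethyl-5-oxo-2-[(E)-{[(1S)-1-phenylethyl]imino}methyl]non-8-enoate | CC(C)(C)[Si](C)(C)OC/C=C(\C)CC[C@](C(C)=C)(C)CC(=O)CC[C@](C)(C(=O)OC)/C=N/[C@@H](C)c1ccccc1
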